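**Plan**

The upper pyran (O1–C2–C3–C4–C4a–C8a) carries three contiguous, mutually trans stereocentres, with ring D of the afzelechin unit on C4. This is the retron of a ring A ortho-quinone methide (O1, C8a, C4a, C4) plus an (E)-alkene (C2=C3).
Retrosynthesis: C3–OH goes back to C3–B; O1–C2 and C3–C4 are then cut together (oxa-[4+2]); last, the bond from the carbinol carbon (future C4) to C8 of the lower flavan (aryllithium + aldehyde) and the styrene C=C (boron–Wittig) are cut.
Forward: afzelechin is perbenzylated, brominated at C8, lithiated and joined to a protected salicylaldehyde. The freed ortho-hydroxybenzhydrol and the (E)-styrylboronate are then united, so the upper ring C is the only ring built, and it is built last.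
Stereochemistry: lower C2/C3 come from natural (2R,3S)-afzelechin. Upper C2, C3 and C4 are set in one step by the alkene geometry (2,3-trans), the aryl-endo approach (2,4-cis) and the chiral phosphoric acid (absolute sense). The C–B to C–O oxidation retains C3.

Key step: step 8

Assumption: (2R,3S)-afzelechin is bought as the isolated natural product; the acid for step 8 is used as the enantiomer whose pocket delivers the 4S adduct.

**Route**

Step 1
Reactants: 1 (2R,3S)-afzelechin
Product: 2 (2R,3S)-5,7,4'-tri-O-benzylafzelechin
Conditions: BnBr (3.3 equiv), K2CO3, DMF, 0 °C to rt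
Reagents that add atoms: benzyl bromide, BrCc1ccccc1
Why: Williamson etherification in which carbonate deprotonates only the three phenols, and capping them shuts off base-induced C2 epimerisation through a ring B quinone methide.

Step 2
Reactants: 2 (2R,3S)-5,7,4'-tri-O-benzylafzelechin
Product: 3 (2R,3S)-3,5,7,4'-tetra-O-benzylafzelechin
Conditions: NaH, BnBr, DMF, 0 °C to rt
Reagents that add atoms: benzyl bromide, BrCc1ccccc1
Why: Williamson etherification of the secondary sodium alkoxide, which touches no stereocentre and removes the last acidic proton before the lithiation.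

Step 3
Reactants: 3 (2R,3S)-3,5,7,4'-tetra-O-benzylafzelechin
Product: 4 (2R,3S)-8-bromo-3,5,7,4'-tetra-O-benzylafzelechin
Conditions: NBS (1.0 equiv), CH2Cl2, −78 °C to 0 °C
Reagents that add atoms: N-bromosuccinimide, O=C1CCC(=O)N1Br
Why: Electrophilic aromatic bromination of the phloroglucinol-type ring, which in per-benzylated flavan-3-ols takes place at C8 rather than C6 or ring B, with one equivalent of NBS at low temperature to avoid dibromination.

Step 4
Reactants: 5 phenol aldehyde 4-benzyloxy-2-hydroxybenzaldehyde
Product: 6 silyl ether 4-benzyloxy-2-(tert-butyldimethylsilyloxy)benzaldehyde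
Conditions: TBSCl, imidazole, CH2Cl2, rt
Reagents that add atoms: tert-butyldimethylsilyl chloride, CC(C)(C)[Si](C)(C)Cl
Why: Silylation of the phenol masks the acidic OH so that it cannot quench the aryllithium of step 5, and the group is later removable without acid.

Step 5
Reactants: 4 (2R,3S)-8-bromo-3,5,7,4'-tetra-O-benzylafzelechin; 6 silyl ether 4-benzyloxy-2-(tert-butyldimethylsilyloxy)benzaldehyde
Product: 8 silyl-protected benzhydrol [4-benzyloxy-2-(tert-butyldimethylsilyloxy)phenyl][(2R,3S)-3,5,7,4'-tetra-O-benzylafzelechin-8-yl]methanol (carbinol epimers), via 8-lithio-3,5,7,4'-tetra-O-benzylafzelechin 7 (not isolated)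
Conditions: n-BuLi, THF, −78 °C; then 6, −78 to −40 °C; H2O quench
Reagents that add atoms: none
Why: Bromine–lithium exchange and 1,2-addition of the aryllithium to a non-enolisable aldehyde, a sequence established for 8-bromo per-benzylated flavan-3-ols; the carbinol epimer mixture is acceptable because this carbon becomes trigonal in step 8, and a possible O-to-O silyl shift is harmless because step 6 removes silicon from either oxygen.

Step 6
Reactants: 8 silyl-protected benzhydrol
Product: 9 benzhydrol (4-benzyloxy-2-hydroxyphenyl)[(2R,3S)-3,5,7,4'-tetra-O-benzylafzelechin-8-yl]methanol (carbinol epimers)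
Conditions: Bu4NF, THF, 0 °C; pH 7 buffer work-up, Et3N-washed silica
Reagents that add atoms: none
Why: Fluoride desilylation is non-acidic and leaves the benzyl ethers and the carbinol untouched, while neutral work-up and base-washed silica should keep the electron-rich benzhydrol from ionising.

Step 7
Reactants: 10 dibenzyl protocatechualdehyde (3,4-bis(benzyloxy)benzaldehyde); 11 bis(pinacolboryl)methane
Product: 13 (E)-2-[3,4-bis(benzyloxy)phenyl]vinylboronic acid pinacol ester, via lithiated bis(pinacolboryl)methane 12 (not isolated)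
Conditions: lithium 2,2,6,6-tetramethylpiperidide (LiTMP), THF, 0 °C; then 10, −78 °C to rt
Reagents that add atoms: none
Why: Boron–Wittig olefination, in which the α-diboryl carbanion adds to the aldehyde and syn elimination of lithium borate from the less crowded adduct should give the (E)-alkenyl pinacol boronate.

Step 8
Reactants: 9 benzhydrol (carbinol epimers); 13 (E)-2-[3,4-bis(benzyloxy)phenyl]vinylboronic acid pinacol ester
Product: 15 boronate cycloadduct hepta-O-benzyl-3-deoxy-3-(pinacolboryl)fisetinidol-(4α→8)-afzelechin, via ring A ortho-quinone methide 14 (not isolated)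
Conditions: 3,3'-bis(2,4,6-triisopropylphenyl)-1,1'-binaphthyl-2,2'-diyl hydrogen phosphate (10 mol %, of the hand selected for the 4S adduct), 13 (2 equiv), 5 Å molecular sieves, toluene, 0 °C to rt
Reagents that add atoms: none
Why: Proposed new method: the phosphoric acid ionises the doubly aryl-stabilised carbinol of 9 to the (E)-ortho-quinone methide 14, held by a hydrogen bond to the chiral phosphate, and the boron-bearing carbon of 13 then bonds to the exocyclic carbon (future C4) while the quinone methide oxygen closes on the aryl-bearing carbon (future C2) in a concerted, asynchronous inverse-demand oxa-[4+2] cycloaddition. The closest known reaction type is the chiral phosphoric acid catalysed [4+2] of in situ ortho-quinone methides with styrenes to 2,4-cis-chromans; a β-boryl styrene as the two-carbon partner is the untested element, reasoned to work because attack through the boron-bearing carbon leaves positive charge on a para-benzyloxybenzylic carbon that is also β to the C–B bond. The upper pyran (ring C) is the one ring closed, by intermolecular [4+2] cycloaddition in which the C3–C4 bond leads and the O1–C2 bond completes the six-membered ring. C2 and C3 come out trans because the addition is suprafacial on the (E)-alkene, C4 comes out cis to the C2 aryl (trans to boron) through the aryl-endo approach to the E quinone methide, and the absolute sense (4S) is dictated by the phosphate pocket, since the stereocentres of the afzelechin unit are too remote to steer the facial choice. The step needs regioselectivity, secured by the 3,4-dialkoxyaryl donor, and ring closure in preference to deborylative alkenyl transfer, secured by the pinacol ester, which does not exchange with the acid or the phenol and is a poor leaving group.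

Step 9
Reactants: 15 boronate cycloadduct
Product: 17 hepta-O-benzylfisetinidol-(4α→8)-afzelechin (upper 3-OH free), via C3 borate ester 16 (not isolated)
Conditions: 30% aq. H2O2, aq. NaOH, THF, 0 °C to rt
Reagents that add atoms: hydrogen peroxide, OO
Why: Oxidation of a secondary alkyl pinacol boronate by alkaline hydrogen peroxide (1,2-shift of C3 from boron to oxygen with retention), the transformation that also turns 3-boryl chromans and flavans from chromene hydroboration into 3-ols, so the 2,3-trans-3,4-trans array is carried over unchanged.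

Step 10
Reactants: 17 hepta-O-benzylfisetinidol-(4α→8)-afzelechin
Product: 18 fisetinidol-(4α→8)-afzelechin (target)
Conditions: H2 (1 atm), Pd(OH)2 on carbon, THF/MeOH, rt; filtration under argon
Reagents that add atoms: none
Why: Hydrogenolysis of six aryl benzyl ethers and one alkyl benzyl ether, the usual end-game for benzylated proanthocyanidins, under which the C4–C8 bond and the cyclic benzylic C2–O bonds are expected to survive at 1 atm and room temperature.

**Compound list**

1 | (2R,3S)-afzelechin | Oc1ccc([C@H]2Oc3cc(O)cc(O)c3C[C@@H]2O)cc1 | starting material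
2 | (2R,3S)-5,7,4'-tri-O-benzylafzelechin | c9ccccc9COc1ccc([C@H]2Oc3cc(OCc9ccccc9)cc(OCc9ccccc9)c3C[C@@H]2O)cc1 | intermediate
3 | (2R,3S)-3,5,7,4'-tetra-O-benzylafzelechin | c9ccccc9COc1ccc([C@H]2Oc3cc(OCc9ccccc9)cc(OCc9ccccc9)c3C[C@@H]2OCc9ccccc9)cc1 | intermediate
4 | (2R,3S)-8-bromo-3,5,7,4'-tetra-O-benzylafzelechin | c9ccccc9COc1ccc([C@H]2Oc3c(c(OCc9ccccc9)cc(OCc9ccccc9)c3Br)C[C@@H]2OCc9ccccc9)cc1 | intermediate
5 | 4-benzyloxy-2-hydroxybenzaldehyde | O=Cc1ccc(OCc2ccccc2)cc1O | starting material
6 | 4-benzyloxy-2-(tert-butyldimethylsilyloxy)benzaldehyde | O=Cc1ccc(OCc2ccccc2)cc1O[Si](C)(C)C(C)(C)C | intermediate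
7 | 8-lithio-3,5,7,4'-tetra-O-benzylafzelechin (not isolated) | c9ccccc9COc1ccc([C@H]2Oc3c(c(OCc9ccccc9)cc(OCc9ccccc9)c3[Li])C[C@@H]2OCc9ccccc9)cc1 | intermediate
8 | [4-benzyloxy-2-(tert-butyldimethylsilyloxy)phenyl][(2R,3S)-3,5,7,4'-tetra-O-benzylafzelechin-8-yl]methanol, both carbinol epimers | c9ccccc9COc1ccc([C@H]2Oc3c(c(OCc9ccccc9)cc(OCc9ccccc9)c3C(O)c3ccc(OCc9ccccc9)cc3O[Si](C)(C)C(C)(C)C)C[C@@H]2OCc9ccccc9)cc1 | intermediate
9 | (4-benzyloxy-2-hydroxyphenyl)[(2R,3S)-3,5,7,4'-tetra-O-benzylafzelechin-8-yl]methanol, both carbinol epimers | c9ccccc9COc1ccc([C@H]2Oc3c(c(OCc9ccccc9)cc(OCc9ccccc9)c3C(O)c3ccc(OCc9ccccc9)cc3O)C[C@@H]2OCc9ccccc9)cc1 | intermediate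
10 | 3,4-bis(benzyloxy)benzaldehyde | O=Cc1ccc(OCc2ccccc2)c(OCc2ccccc2)c1 | starting material
11 | bis(pinacolboryl)methane, 2,2'-methylenebis(4,4,5,5-tetramethyl-1,3,2-dioxaborolane) | CC1(C)OB(CB2OC(C)(C)C(C)(C)O2)OC1(C)C | starting material
12 | lithiated bis(pinacolboryl)methane (not isolated) | [Li]C(B1OC(C)(C)C(C)(C)O1)B1OC(C)(C)C(C)(C)O1 | intermediate
13 | (E)-2-[3,4-bis(benzyloxy)phenyl]vinylboronic acid pinacol ester | CC1(C)OB(/C=C/c2ccc(OCc3ccccc3)c(OCc3ccccc3)c2)OC1(C)C | intermediate
14 | (E)-3-benzyloxy-6-{[(2R,3S)-3,5,7,4'-tetra-O-benzylafzelechin-8-yl]methylidene}cyclohexa-2,4-dien-1-one, the ring A ortho-quinone methide (not isolated) | c9ccccc9COc1ccc([C@H]2Oc3c(c(OCc9ccccc9)cc(OCc9ccccc9)c3/C=C3\C=CC(OCc9ccccc9)=CC3=O)C[C@@H]2OCc9ccccc9)cc1 | intermediate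
15 | hepta-O-benzyl-3-deoxy-3-(pinacolboryl)fisetinidol-(4α→8)-afzelechin; upper unit 2,3-trans-3,4-trans (2S,3S,4S by the sequence rules because boron lowers the rank of C3; same spatial arrangement as the 3-ol), lower unit (2R,3S) | c9ccccc9COc1ccc([C@H]2Oc3c(c(OCc9ccccc9)cc(OCc9ccccc9)c3[C@@H]3c4ccc(OCc9ccccc9)cc4O[C@H](c4ccc(OCc9ccccc9)c(OCc9ccccc9)c4)[C@H]3B3OC(C)(C)C(C)(C)O3)C[C@@H]2OCc9ccccc9)cc1 | intermediate
16 | O3-(pinacolboryl) derivative of 17, the C3–O–B borate ester (not isolated) | c9ccccc9COc1ccc([C@H]2Oc3c(c(OCc9ccccc9)cc(OCc9ccccc9)c3[C@@H]3c4ccc(OCc9ccccc9)cc4O[C@H](c4ccc(OCc9ccccc9)c(OCc9ccccc9)c4)[C@H]3OB3OC(C)(C)C(C)(C)O3)C[C@@H]2OCc9ccccc9)cc1 | intermediate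
17 | hepta-O-benzylfisetinidol-(4α→8)-afzelechin, upper unit (2R,3S,4S) with free 3-OH, lower unit (2R,3S) | c9ccccc9COc1ccc([C@H]2Oc3c(c(OCc9ccccc9)cc(OCc9ccccc9)c3[C@@H]3c4ccc(OCc9ccccc9)cc4O[C@H](c4ccc(OCc9ccccc9)c(OCc9ccccc9)c4)[C@H]3O)C[C@@H]2OCc9ccccc9)cc1 | intermediate
18 | fisetinidol-(4α→8)-afzelechin, upper unit (2R,3S,4S), lower unit (2R,3S) | Oc1ccc([C@H]2Oc3c(c(O)cc(O)c3[C@@H]3c4ccc(O)cc4O[C@H](c4ccc(O)c(O)c4)[C@H]3O)C[C@@H]2O)cc1 | target

**Step count and risks**

Total step count: 10. Longest linear sequence: 8 steps (steps 1, 2, 3, 5, 6, 8, 9, 10).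

Step 8 (Proposed new method). Three processes could defeat it:
- The boron-bearing alkene carbon may add too slowly to the hindered, strongly stabilised quinone methide, which would then be lost to self-condensation or to oxa-Michael capture by the phenol of 9.
- Boron may be lost after C–C bond formation (alkenyl transfer) in place of ring closure.
- Facial or endo/exo selectivity may be poor, because only the catalyst differentiates the two faces.

Fallback in known chemistry, setting out from compound 3 and coming back at compound 17: the upper unit is introduced as a C4 electrophile in place of being built on the lower unit. Purchased (+)-fustin F1, which already holds the upper C2/C3 configuration, would be benzylated at its three phenols (BnBr, K2CO3, DMF) to 7,3',4'-tri-O-benzylfustin F2. Reduction with NaBH4 (THF/EtOH, 0 °C) would give the 2,3-trans-flavan-3,4-diol tri-O-benzylmollisacacidin F3. Ionisation of F3 at C4 with TMSOTf in CH2Cl2 at −40 °C in the presence of excess 3 should give 17 by Friedel–Crafts attack of C8 of 3 anti to the C3 hydroxyl (3,4-trans, 4α). This is the classical flavan-3,4-diol/flavan-3-ol condensation; C6-linked and 4β isomers would be expected as minor products to be separated by chromatography. Step 10 then follows unchanged.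

Step 6. The very electron-rich ortho-hydroxybenzhydrol may ionise during desilylation, work-up or chromatography, and the quinone methide so formed would oligomerise or pick up nucleophiles before the catalyst is present.

Fallback setting out from compound 8 and coming back at compound 9: Dess–Martin periodinane with NaHCO3 in CH2Cl2 would oxidise 8 to the silyl-protected benzophenone F4. Bu4NF would then give the 2-hydroxybenzophenone F5, a hydrogen-bonded, acid-tolerant compound that can be chromatographed freely. NaBH4 in THF/MeOH at 0 °C would reduce F5 to 9 immediately before step 8, so the labile carbinol is only extracted, dried and used, never exposed to fluoride salts or silica.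

Step 10. Once the para-oxygenated aryl groups are unmasked, hydrogenolytic opening of the pyran rings at the benzylic C2–O bonds may set in. The reaction may also stall with the alkyl benzyl ether still in place, and the free octaphenol may oxidise in air during catalyst removal.

Fallback setting out from compound 17 and coming back at compound 18, making no new compound (F0): non-reductive Lewis-acid debenzylation with BCl3 and pentamethylbenzene as benzyl-cation scavenger in CH2Cl2 at −78 °C, then methanol quench. The 5-deoxy upper unit makes the interflavan bond robust to acid, and the scavenger should prevent C-benzylation of the phloroglucinol ring.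

Further compounds
F1 | step 8 | (+)-fustin, (2R,3R)-3,7,3',4'-tetrahydroxyflavanone (purchased) | O=C1c2ccc(O)cc2O[C@H](c2ccc(O)c(O)c2)[C@H]1O
F2 | step 8 | (2R,3R)-7,3',4'-tri-O-benzylfustin | O=C1c2ccc(OCc9ccccc9)cc2O[C@H](c2ccc(OCc9ccccc9)c(OCc9ccccc9)c2)[C@H]1O
F3 | step 8 | (2R,3S,4R)-7,3',4'-tris(benzyloxy)flavan-3,4-diol (tri-O-benzylmollisacacidin) | O[C@@H]1c2ccc(OCc9ccccc9)cc2O[C@H](c2ccc(OCc9ccccc9)c(OCc9ccccc9)c2)[C@H]1O
F4 | step 6 | [4-benzyloxy-2-(tert-butyldimethylsilyloxy)phenyl][(2R,3S)-3,5,7,4'-tetra-O-benzylafzelechin-8-yl]methanone | c9ccccc9COc1ccc([C@H]2Oc3c(c(OCc9ccccc9)cc(OCc9ccccc9)c3C(=O)c3ccc(OCc9ccccc9)cc3O[Si](C)(C)C(C)(C)C)C[C@@H]2OCc9ccccc9)cc1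
F5 | step 6 | (4-benzyloxy-2-hydroxyphenyl)[(2R,3S)-3,5,7,4'-tetra-O-benzylafzelechin-8-yl]methanone | c9ccccc9COc1ccc([C@H]2Oc3c(c(OCc9ccccc9)cc(OCc9ccccc9)c3C(=O)c3ccc(OCc9ccccc9)cc3O)C[C@@H]2OCc9ccccc9)cc1
F0 | step 10 | none | none
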